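Start from the starting material. It is consumed while intermediates A and B, product and trapped intermediate appear.

in all of them: capture agent 0.0156 M

| flask | starting material | coupling partner | temperature | remark | time |
|---|---|---|---|---|---|
| delta | 0.026 M | 0.0468 M | −25 °C | run made earlier |  |
| gamma | 0.039 M | 0.0468 M | −10 °C | run made earlier |  |
| theta | 0.052 M | 0.023 M | −25 °C | run made earlier |  |
| spring | 0.052 M | 0.0468 M | −20 °C |  | 5.0 h |
| summer | 0.052 M | 0.0468 M | −10 °C |  | 5.0 h |
| midnight | 0.052 M | 0.0468 M | 0 °C |  | 5.0 h |

| run | time / h | trapped intermediate / % | intermediate A / % | product / % | starting material / % | intermediate B / % |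
|---|---|---|---|---|---|---|
| delta | 0.417 | 0 | 2.1 | 0 | 97.0 | 0 |
| delta | 0.667 | 0 | 3.7 | 0.3 | 97.0 | 0.8 |
| delta | 1.00 | 0.2 | 4.6 | 0 | 95.6 | 0.3 |
| delta | 2.00 | 0.1 | 8.0 | 0.1 | 90.7 | 1.6 |
| delta | 3.00 | 0.9 | 9.2 | 1.5 | 87.0 | 3.1 |
| delta | 5.00 | 0.9 | 11.7 | 3.6 | 79.1 | 5.9 |
| gamma | 0.500 | 0.9 | 7.5 | 0.7 | 86.9 | 3.3 |
| gamma | 1.00 | 1.2 | 8.0 | 4.4 | 79.6 | 8.1 |
| gamma | 1.50 | 0.4 | 7.8 | 6.8 | 72.8 | 11.8 |
| gamma | 2.00 | 1.5 | 7.3 | 9.4 | 67.8 | 14.7 |
| gamma | 2.50 | 2.1 | 6.6 | 11.1 | 61.8 | 17.8 |
| gamma | 3.00 | 3.1 | 6.1 | 13.2 | 57.4 | 20.9 |
| theta | 1.00 | 0 | 5.3 | 0 | 95.1 | 0.6 |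
| theta | 2.00 | 0 | 7.7 | 0.2 | 90.4 | 1.7 |
| theta | 3.00 | 0.9 | 10.4 | 0.9 | 86.5 | 2.5 |
| theta | 4.00 | 0.5 | 11.0 | 2.0 | 82.8 | 3.7 |
| theta | 5.00 | 1.6 | 11.2 | 3.1 | 79.8 | 5.5 |

(each reading ± 0.5 percentage points)

- the numbers in the tables scatter by 0.5 percentage points (one standard deviation)

1. which of these there is most of at the end, counted by the starting material in it, spring (product / intermediate A / trapped intermediate / starting material / intermediate B)
2. which of these there is most of at the end, counted by the starting material in it, summer (product / intermediate A / trapped intermediate / starting material / intermediate B)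
3. which of these there is most of at the end, counted by the starting material in it, midnight (product / intermediate A / trapped intermediate / starting material / intermediate B)
4. the largest of these amounts at the end, in percent of the starting material charged, spring
5. the largest of these amounts at the end, in percent of the starting material charged, summer
6. the largest of these amounts at the end, in percent of the starting material charged, midnight

One thing looks wrong at first. The delta run has half the starting material of the theta run and twice the coupling partner, yet at 5.00 h delta keeps 79.1% and theta 79.8%. These two readings differ by 0.7 percentage points, each with a scatter of 0.5 points, so we read the loss as first order, with one decay constant for both runs. The last readings of delta and gamma give: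

k at −25 °C = 0.0469 h⁻¹; k at −10 °C = 0.185 h⁻¹

Ea/R = 5980 K

At its last reading the gamma run shows intermediate B as a share s = 49.1% of what has left the starting material. We hold that share fixed and ask when the two amounts stand equal:

t = ln((1 + s)/s) / k

For the midnight flask k = 0.425 h⁻¹, so t = 2.62 h. We call this the hand-over time: on the fixed share, starting material stands above intermediate B before it and below intermediate B after it.

In spring it is 14.7 h and in summer 6.01 h, both longer than 5.0 h, while midnight's is shorter. We therefore expect starting material at 68.6% in spring and 39.7% in summer, and intermediate B at 43.2% at midnight. That last figure may run low, since the gamma run's share read 39.7% at 1.00 h, less than s.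

The forecast names starting material at 69% for spring, starting material at 39.5% for summer and intermediate B at 45% for midnight, a little above our midnight figure: “B probably leads at about 45%, though this is uncertain because trapping may drain it”.

The flasks give starting material at 68.0%, starting material at 40.9% and intermediate B at 55.1%.

    capture agent + intermediate A → trapped intermediate (k = 0.0478 L mol⁻¹ min⁻¹, Ea = 57.0 kJ mol⁻¹)
    intermediate A → intermediate B (k = 0.00751 min⁻¹, Ea = 71.0 kJ mol⁻¹)
    starting material ⇌ intermediate A (K = 0.375, k = 0.00184 min⁻¹, Ea = 75.0 kJ mol⁻¹, ΔH = −43.0 kJ mol⁻¹)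
    intermediate B ⇌ product (K = 1.41, k = 0.0124 min⁻¹, Ea = 82.0 kJ mol⁻¹, ΔH = −36.0 kJ mol⁻¹)
    (constants at −20 °C)

In the midnight flask at 2.50 h, starting material stands at 40.4% against 38.5% of intermediate B, just before the hand-over time of 2.62 h. The amount is where the numbers part: intermediate B's share in that flask ends at 66.6%, above the 49.1% carried from gamma, and intermediate B ends 10 points above the forecast. For the same flask at −15 °C we reckon k = 0.119 h⁻¹ and a hand-over time of 9.32 h, longer than 5.0 h. At its end starting material stands at 54.8% against 18.5% of intermediate B.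

The readings are simulated for substances that don't exist; noise was put on by code.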